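**Retrosynthetic overview**

- The two free phenols are unmasked last: fluoride removes the ring B silyl group, then thiolate cleaves the ring A methyl ether.
- The route rests on ring B, the benzene ring joined through C1' to C2 of the benzofuran. It carries OMe on C3' and OH on C5' on either side of C4'–H, with prenyl groups on C2' and C6'.
- Ring B is the last ring made: a siloxyalkyne (supplying C5'–O and C6'–prenyl) adds across C3/C6 of a 4-methoxy-2-pyrone (supplying C1' to C4' with aryl, prenyl, OMe and H), and CO2 is then lost, so the two oxygens are different from the outset.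
- The pyrone comes from O-methylation of the 4-hydroxypyrone, itself from a silyl enol ether and malonyl dichloride; the ketone comes from a Weinreb amide and homoprenyl Grignard. Ring order: benzofuran (bought), pyrone ring, ring B.
- The siloxyalkyne comes from 5-methylhex-4-en-1-yne by ynolate formation and O-silylation; the enyne comes from prenyl bromide and ethynylmagnesium bromide.

Key step: step 8

Assumption: the target has no stereocentre, so the geometry of the silyl enol ether and the racemic nature of the transient intermediates have no bearing on the product.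

**Route**

Step 1
Reactants: 1 6-methoxy-1-benzofuran-2-carboxylic acid
Product: 3 N,6-dimethoxy-N-methyl-1-benzofuran-2-carboxamide, via acyl imidazolide 2 (not isolated)
Conditions: 1,1'-carbonyldiimidazole (CDI), CH2Cl2, rt; then MeNHOMe·HCl, rt
Reagents that add atoms: N,O-dimethylhydroxylamine hydrochloride, Cl.CNOC
Why: Weinreb amide formation, in which CDI turns the acid into the acyl imidazolide and this acylates the hydroxylamine nitrogen, the imidazole set free taking up the HCl.

Step 2
Reactants: 3 N,6-dimethoxy-N-methyl-1-benzofuran-2-carboxamide; 4 5-bromo-2-methylpent-2-ene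
Product: 6 1-(6-methoxy-1-benzofuran-2-yl)-5-methylhex-4-en-1-one, via Grignard reagent 5 (not isolated)
Conditions: 4, Mg, THF, rt; then 3, 0 °C; aq NH4Cl
Reagents that add atoms: none
Why: Weinreb ketone synthesis, in which the magnesium-chelated tetrahedral adduct collapses to the ketone only on work-up, so a single addition of the homoprenyl Grignard reagent is expected.

Step 3
Reactants: 6 1-(6-methoxy-1-benzofuran-2-yl)-5-methylhex-4-en-1-one
Product: 7 {[(1Z)-1-(6-methoxy-1-benzofuran-2-yl)-5-methylhexa-1,4-dien-1-yl]oxy}trimethylsilane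
Conditions: LiN(iPr)2, THF, −78 °C; Me3SiCl, −78 °C → rt
Reagents that add atoms: chlorotrimethylsilane, C[Si](C)(C)Cl
Why: Silyl enol ether formation by kinetic deprotonation at the only enolisable carbon and O-silylation of the lithium enolate; the Z isomer is expected, but the geometry is lost in the pyrone.

Step 4
Reactants: 7 {[(1Z)-1-(6-methoxy-1-benzofuran-2-yl)-5-methylhexa-1,4-dien-1-yl]oxy}trimethylsilane; 8 malonyl dichloride
Product: 10 4-hydroxy-6-(6-methoxy-1-benzofuran-2-yl)-5-(3-methylbut-2-en-1-yl)-2H-pyran-2-one, via diketo acid chloride 9 (not isolated)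
Conditions: Et2O, −78 °C → rt
Reagents that add atoms: none
Why: Pyrone synthesis from a silyl enol ether and malonyl dichloride, in which C-acylation gives the 1,3-diketone acid chloride and its enol oxygen closes onto the second acyl chloride, so the former ketone carbon becomes C6 and the prenyl-bearing carbon becomes C5.

Step 5
Reactants: 10 4-hydroxy-6-(6-methoxy-1-benzofuran-2-yl)-5-(3-methylbut-2-en-1-yl)-2H-pyran-2-one
Product: 11 4-methoxy-6-(6-methoxy-1-benzofuran-2-yl)-5-(3-methylbut-2-en-1-yl)-2H-pyran-2-one
Conditions: Me2SO4, K2CO3, acetone, reflux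
Reagents that add atoms: dimethyl sulfate, COS(=O)(=O)OC
Why: O-alkylation of the potassium salt of the vinylogous acid with a hard methylating agent, which with 4-hydroxy-2-pyrones favours the 4-methoxy-2-pyrone over the 2-methoxy-4-pyrone.

Step 6
Reactants: 12 1-bromo-3-methylbut-2-ene; 13 ethynylmagnesium bromide
Product: 14 5-methylhex-4-en-1-yne
Conditions: 13 (1.5 equiv), CuCl (5 mol %), THF, 0 → 50 °C; distil
Reagents that add atoms: none
Why: Copper-catalysed allyl–alkynyl coupling at the unhindered primary carbon of prenyl bromide should give the skipped enyne, and excess acetylide suppresses a second allylation.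

Step 7
Reactants: 14 5-methylhex-4-en-1-yne
Product: 17 triisopropyl[(5-methylhex-4-en-1-yn-1-yl)oxy]silane, via lithium acetylide 15 (not isolated), via lithium ynolate 16 (not isolated)
Conditions: LiN(SiMe3)2 (2.2 equiv), t-BuOOH, THF, −78 → 0 °C; then iPr3SiOTf, −78 → 0 °C; aq NaHCO3
Reagents that add atoms: tert-butyl hydroperoxide, CC(C)(C)OO; triisopropylsilyl trifluoromethanesulfonate, CC(C)[Si](OS(=O)(=O)C(F)(F)F)(C(C)C)C(C)C
Why: Oxidation of the lithium acetylide by lithium tert-butyl peroxide gives the lithium ynolate (acetylide-to-ynolate oxidation), and the bulky silyl triflate traps it on oxygen to give the siloxyalkyne.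

Step 8
Reactants: 11 4-methoxy-6-(6-methoxy-1-benzofuran-2-yl)-5-(3-methylbut-2-en-1-yl)-2H-pyran-2-one; 17 triisopropyl[(5-methylhex-4-en-1-yn-1-yl)oxy]silane
Product: 19 6-methoxy-2-[3-methoxy-2,6-bis(3-methylbut-2-en-1-yl)-5-(triisopropylsilyloxy)phenyl]-1-benzofuran, via bridged lactone 18 (not isolated)
Conditions: 17 (3 equiv), PhMe, sealed tube, 130 °C
Reagents that add atoms: none
Why: Proposed new method: the HOMO of the ynol silyl ether is largest on the prenyl-bearing carbon and the LUMO of the 2-pyrone is largest on C6, so an asynchronous, possibly stepwise polar [4+2] addition is expected in which that carbon bonds to pyrone C6 and the silyloxy carbon to C3, giving the 2-oxabicyclo[2.2.2]octadienone 18, which loses CO2 by retro-[4+2] under the same heating. The closest known reaction type is the inverse-electron-demand Diels–Alder reaction of 2-pyrones with ynamines and other electron-rich alkynes followed by CO2 extrusion; what has not been shown is a siloxyalkyne adding to a 4-alkoxy-5,6-disubstituted pyrone, whose methoxy group raises the LUMO. Ring B is closed as a six-membered carbocycle by intermolecular [4+2] cycloaddition across pyrone C3 and C6 (new bonds C1'–C6' and C4'–C5') and is made aromatic by the cycloreversion. No stereocentre remains, since the two bridgehead centres of 18 are transient and vanish when CO2 leaves. The step needs regioselectivity, and polarity (nucleophilic alkyne carbon to electrophilic C6, ketenium-like silyloxy carbon to nucleophilic C3) and sterics (the bulky silyloxy end goes to the unsubstituted C3–H terminus) point the same way; the two trisubstituted alkenes are unactivated and should not compete as dienophiles. Excess alkyne is used because thermal isomerisation of 17 to the silylketene is the main competing drain.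

Step 9
Reactants: 19 6-methoxy-2-[3-methoxy-2,6-bis(3-methylbut-2-en-1-yl)-5-(triisopropylsilyloxy)phenyl]-1-benzofuran
Product: 20 5-methoxy-3-(6-methoxy-1-benzofuran-2-yl)-2,4-bis(3-methylbut-2-en-1-yl)phenol
Conditions: Bu4NF, THF, 0 °C; aq NH4Cl
Reagents that add atoms: none
Why: Fluoride cleavage of the aryl silyl ether (desilylation driven by Si–F bond formation) under non-acidic conditions, which keeps the ortho-prenyl phenol from cyclising to a chroman.

Step 10
Reactants: 20 5-methoxy-3-(6-methoxy-1-benzofuran-2-yl)-2,4-bis(3-methylbut-2-en-1-yl)phenol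
Product: 21 2-[3-hydroxy-5-methoxy-2,6-bis(3-methylbut-2-en-1-yl)phenyl]-1-benzofuran-6-ol
Conditions: NaSEt (5 equiv), DMF, 130 °C, Ar; aq NH4Cl
Reagents that add atoms: none
Why: Thiolate SN2 O-demethylation, in which the ring B phenol is deprotonated first and its phenoxide makes the ring B aryloxide a far poorer leaving group, so only the ring A methyl ether should be cleaved while the basic medium leaves both prenyl groups intact.

**Compound list**

1 | 6-methoxy-1-benzofuran-2-carboxylic acid | COc1ccc2cc(C(=O)O)oc2c1 | starting material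
2 | (1H-imidazol-1-yl)(6-methoxy-1-benzofuran-2-yl)methanone (not isolated) | O=C(c1cc2ccc(OC)cc2o1)n1ccnc1 | intermediate
3 | N,6-dimethoxy-N-methyl-1-benzofuran-2-carboxamide | CON(C)C(=O)c1cc2ccc(OC)cc2o1 | intermediate
4 | 5-bromo-2-methylpent-2-ene | CC(C)=CCCBr | starting material
5 | (4-methylpent-3-en-1-yl)magnesium bromide (not isolated) | CC(C)=CCC[Mg]Br | intermediate
6 | 1-(6-methoxy-1-benzofuran-2-yl)-5-methylhex-4-en-1-one | COc1ccc2cc(C(=O)CCC=C(C)C)oc2c1 | intermediate
7 | {[(1Z)-1-(6-methoxy-1-benzofuran-2-yl)-5-methylhexa-1,4-dien-1-yl]oxy}trimethylsilane | C[Si](C)(C)O/C(=C\CC=C(C)C)c1cc2ccc(OC)cc2o1 | intermediate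
8 | malonyl dichloride | O=C(Cl)CC(=O)Cl | starting material
9 | 5-(6-methoxy-1-benzofuran-2-yl)-4-(3-methylbut-2-en-1-yl)-3,5-dioxopentanoyl chloride (racemic, enolisable; not isolated) | O=C(Cl)CC(=O)C(CC=C(C)C)C(=O)c1cc2ccc(OC)cc2o1 | intermediate
10 | 4-hydroxy-6-(6-methoxy-1-benzofuran-2-yl)-5-(3-methylbut-2-en-1-yl)-2H-pyran-2-one | COc1ccc2cc(-c3oc(=O)cc(O)c3CC=C(C)C)oc2c1 | intermediate
11 | 4-methoxy-6-(6-methoxy-1-benzofuran-2-yl)-5-(3-methylbut-2-en-1-yl)-2H-pyran-2-one | COc1ccc2cc(-c3oc(=O)cc(OC)c3CC=C(C)C)oc2c1 | intermediate
12 | 1-bromo-3-methylbut-2-ene | CC(C)=CCBr | starting material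
13 | ethynylmagnesium bromide (THF solution) | C#C[Mg]Br | starting material
14 | 5-methylhex-4-en-1-yne | C#CCC=C(C)C | intermediate
15 | (5-methylhex-4-en-1-yn-1-yl)lithium (not isolated) | [Li]C#CCC=C(C)C | intermediate
16 | lithium 5-methylhex-4-en-1-yn-1-olate (not isolated) | [Li]OC#CCC=C(C)C | intermediate
17 | triisopropyl[(5-methylhex-4-en-1-yn-1-yl)oxy]silane | CC(C)=CCC#CO[Si](C(C)C)(C(C)C)C(C)C | intermediate
18 | 5-methoxy-1-(6-methoxy-1-benzofuran-2-yl)-6,7-bis(3-methylbut-2-en-1-yl)-8-(triisopropylsilyloxy)-2-oxabicyclo[2.2.2]octa-5,7-dien-3-one (racemic, bridgeheads fixed relative to each other by the bicycle, one enantiomer drawn; not isolated) | O=C1O[C@]2(c3cc4ccc(OC)cc4o3)C(CC=C(C)C)=C(OC)[C@H]1C(O[Si](C(C)C)(C(C)C)C(C)C)=C2CC=C(C)C | intermediate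
19 | 6-methoxy-2-[3-methoxy-2,6-bis(3-methylbut-2-en-1-yl)-5-(triisopropylsilyloxy)phenyl]-1-benzofuran | COc1ccc2cc(-c3c(CC=C(C)C)c(OC)cc(O[Si](C(C)C)(C(C)C)C(C)C)c3CC=C(C)C)oc2c1 | intermediate
20 | 5-methoxy-3-(6-methoxy-1-benzofuran-2-yl)-2,4-bis(3-methylbut-2-en-1-yl)phenol | COc1ccc2cc(-c3c(CC=C(C)C)c(OC)cc(O)c3CC=C(C)C)oc2c1 | intermediate
21 | 2-[3-hydroxy-5-methoxy-2,6-bis(3-methylbut-2-en-1-yl)phenyl]-1-benzofuran-6-ol | COc1cc(O)c(CC=C(C)C)c(-c2cc3ccc(O)cc3o2)c1CC=C(C)C | target

**Step count**

Total steps: 10. Longest linear sequence: 8 (steps 1, 2, 3, 4, 5, 8, 9, 10).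

**Steps most likely to fail**

1. Step 8. Addition at pyrone C6 may be too slow, because the 4-methoxy group lowers its electrophilicity and the 5-prenyl and 6-aryl groups shield it; thermal silyl migration of the siloxyalkyne to the silylketene would then consume the alkyne first. The fallback uses known ionic chemistry, sets out from pyrone 11 and bromide 4, and comes back at phenol 20, so step 9 is not needed. Michaelis–Arbuzov reaction of 4 with P(OEt)3 (neat, 150 °C) gives diethyl (4-methylpent-3-en-1-yl)phosphonate F1. Its lithio derivative (n-BuLi, THF, −78 °C) is acylated by the lactone carbonyl of 11, and the enol lactone opens to the β-ketophosphonate F2. With K2CO3 and 18-crown-6 in warm toluene the phosphonate carbanion closes onto the aryl ketone by intramolecular Horner–Wadsworth–Emmons olefination, and the cyclohexadienone formed tautomerises to 20. This is the enol-lactone annulation by phosphonate acylation and Horner–Wadsworth–Emmons closure, known for making cyclohexenones. The pyrone carbonyl carbon becomes C5' with its oxygen as the free hydroxyl, the phosphonate carbon becomes C6' with its prenyl group, and the 4-methoxy group stays on C3', so the ring B oxygens remain differentiated.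

2. Step 7. Oxidation of the acetylide may stall, the doubly activated CH2 of the skipped enyne may be deprotonated and the enyne isomerised by excess amide base, and the siloxyalkyne may hydrolyse during purification. The fallback sets out from bromide 12, replaces steps 6 and 7, and comes back at siloxyalkyne 17 through ynolate 16. Palladium-catalysed ethoxycarbonylation of 12 (CO, EtOH, PdCl2(PPh3)2, K2CO3) gives ethyl 4-methylpent-3-enoate F5. Under Kowalski ester homologation conditions (CH2Br2, lithium 2,2,6,6-tetramethylpiperidide, THF, −78 °C; LiN(SiMe3)2; then n-BuLi, −78 °C → rt) it passes through lithium 1,1-dibromo-5-methylhexa-1,4-dien-2-olate F6 and rearranges to ynolate 16, which iPr3SiCl silylates on oxygen to give 17.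

3. Step 4. The hydrogen chloride released on ring closure may add to the trisubstituted alkene of the prenyl group, and O-acylation or self-condensation of malonyl dichloride may compete with C-acylation. The fallback sets out from Weinreb amide 3 and bromide 12, replaces steps 2 to 4, and comes back at hydroxypyrone 10. γ-Alkylation of the dianion of ethyl acetoacetate (NaH, then n-BuLi, THF, 0 °C) with 12 gives ethyl 7-methyl-3-oxooct-6-enoate F3. Its dianion (LiN(iPr)2, 2.2 equiv, THF, −78 °C) is acylated at the γ-carbon by 3 to give ethyl 5-(6-methoxy-1-benzofuran-2-yl)-4-(3-methylbut-2-en-1-yl)-3,5-dioxopentanoate F4. DBU in toluene at reflux lactonises F4 to 10; no strong acid meets the prenyl group.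

**Further compounds**

F1 | step 8 | diethyl (4-methylpent-3-en-1-yl)phosphonate | CCOP(=O)(OCC)CCC=C(C)C
F2 | step 8 | diethyl [(3E)-4-methoxy-6-(6-methoxy-1-benzofuran-2-yl)-1,5-bis(3-methylbut-2-en-1-yl)-2,6-dioxohex-3-en-1-yl]phosphonate (open keto form, mixture of diastereomers) | CCOP(=O)(OCC)C(CC=C(C)C)C(=O)/C=C(/OC)C(CC=C(C)C)C(=O)c1cc2ccc(OC)cc2o1
F3 | step 4 | ethyl 7-methyl-3-oxooct-6-enoate | CCOC(=O)CC(=O)CCC=C(C)C
F4 | step 4 | ethyl 5-(6-methoxy-1-benzofuran-2-yl)-4-(3-methylbut-2-en-1-yl)-3,5-dioxopentanoate (racemic, enolisable) | CCOC(=O)CC(=O)C(CC=C(C)C)C(=O)c1cc2ccc(OC)cc2o1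
F5 | step 7 | ethyl 4-methylpent-3-enoate | CCOC(=O)CC=C(C)C
F6 | step 7 | lithium 1,1-dibromo-5-methylhexa-1,4-dien-2-olate | [Li]OC(CC=C(C)C)=C(Br)Br
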